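**Retrosynthetic overview**

1. The strategy rests on the fully substituted 1,4-benzoquinone ring: C1 and C4 are the para carbonyls, C2 and C5 carry OMe, C3 carries indol-3-yl (indole B) and C6 carries 2-(2-methylbut-3-en-2-yl)indol-3-yl (indole A); the target has no stereocentre.
2. After removal of the two N-protecting groups, the quinone C1–C2 bond is opened retro-electrocyclically to 4-alkenyl-4-hydroxycyclobutenone 16; its four ring carbons become C1, C6, C5 and C4, and its (Z)-1-indolyl-2-methoxyvinyl arm becomes C3–C2.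
3. 16 is cut at the carbinol–vinyl bond into vinyllithium 15 (from indole-3-carbaldehyde by N-silylation, Wittig methoxymethylenation, bromination–dehydrobromination and Br–Li exchange) and cyclobutenedione 9.
4. 9 comes from 2-(2-methylbut-3-en-2-yl)indole 5 by C3 chlorosquarylation with squaric acid dichloride, methanolysis and N-acylation; 5 comes from a Madelung closure of the 2-methylanilide of 2,2-dimethylbut-3-enoic acid.
5. Ring order: the pyrrole ring of indole A (step 2), then the quinone ring (step 9); the benzene rings, indole B and the four-membered ring are bought.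

Key step: step 9

Remark on the chemistry: the nitrogen of indole A is carried as its methyl carbamate from step 4 to step 10. Its N–H, acidified by the cyclobutenedione, would otherwise be deprotonated by the vinyllithium, and the indolide would turn the carbonyl that must be attacked into a vinylogous amidate. Squaric acid dichloride is taken as a commercial reagent.

**Route**

Step 1
Reactants: 1 2,2-dimethylbut-3-enoic acid; 2 2-methylaniline
Product: 4 N-(2-methylphenyl)-2,2-dimethylbut-3-enamide, via 2,2-dimethylbut-3-enoyl chloride 3 (not isolated)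
Conditions: (COCl)2, DMF (cat.), CH2Cl2, 0 °C → rt; then 2, Et3N, CH2Cl2, 0 °C → rt
Reagents that add atoms: none
Why: Acid chloride formation followed by N-acylation of the aniline (Schotten–Baumann-type amide formation) is dependable for this α-quaternary, non-enolizable acid, and the vinyl group is inert in both stages.

Step 2
Reactants: 4 N-(2-methylphenyl)-2,2-dimethylbut-3-enamide
Product: 5 2-(2-methylbut-3-en-2-yl)-1H-indole
Conditions: n-BuLi (3 equiv), THF, −20 °C → rt; H2O
Reagents that add atoms: none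
Why: Madelung indole synthesis in its alkyllithium variant, in which the N,benzylic-dilithiated anilide attacks its own non-enolizable amide carbonyl and loses LiOH, as is established for the analogous pivalanilide; the isolated terminal alkene should not be carbolithiated under these conditions.

Step 3
Reactants: 5 2-(2-methylbut-3-en-2-yl)-1H-indole; 6 3,4-dichlorocyclobut-3-ene-1,2-dione (squaric acid dichloride)
Product: 8 3-methoxy-4-[2-(2-methylbut-3-en-2-yl)-1H-indol-3-yl]cyclobut-3-ene-1,2-dione, via semisquaric chloride 7 (not isolated)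
Conditions: 6 (1.05 equiv), CH2Cl2, 0 °C → rt; evaporate; MeOH, rt → 40 °C
Reagents that add atoms: methanol, CO
Why: Uncatalysed Friedel–Crafts-type chlorosquarylation, in which the nucleophilic indole C3 adds to a vinylogous acid chloride carbon of 6 and expels chloride, followed by addition–elimination of methanol at the remaining C–Cl; the deactivated vinylogous-amide product and the bulky C2 substituent should stop a second arylation.

Step 4
Reactants: 8 3-methoxy-4-[2-(2-methylbut-3-en-2-yl)-1H-indol-3-yl]cyclobut-3-ene-1,2-dione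
Product: 9 methyl 3-(2-methoxy-3,4-dioxocyclobut-1-en-1-yl)-2-(2-methylbut-3-en-2-yl)indole-1-carboxylate
Conditions: NaH, ClCO2Me, THF, 0 °C → rt
Reagents that add atoms: methyl chloroformate, COC(=O)Cl
Why: N-acylation of an indole (carbamate formation) through the sodium indolide, which forms readily because the cyclobutenedione acidifies the N–H, with a small chloroformate that should reach the nitrogen despite the neighbouring quaternary carbon; the carbamate removes the acidic proton and damps donation from indole A into the carbonyl to be attacked in step 8.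

Step 5
Reactants: 10 1H-indole-3-carbaldehyde
Product: 11 1-(triisopropylsilyl)indole-3-carbaldehyde
Conditions: NaH, THF, 0 °C; i-Pr3SiCl, 0 °C → rt
Reagents that add atoms: chlorotriisopropylsilane, CC(C)[Si](Cl)(C(C)C)C(C)C
Why: N-silylation of the sodium indolide; the bulky silyl group shields C2 and withstands the organolithium reagents used later.

Step 6
Reactants: 11 1-(triisopropylsilyl)indole-3-carbaldehyde
Product: 12 3-(2-methoxyethenyl)-1-(triisopropylsilyl)indole (E/Z mixture)
Conditions: MeOCH2PPh3Cl, NaN(SiMe3)2, THF, 0 °C; then 11, 0 °C → rt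
Reagents that add atoms: (methoxymethyl)triphenylphosphonium chloride, COC[P+](c1ccccc1)(c1ccccc1)c1ccccc1.[Cl-]
Why: Wittig reaction of the aldehyde with (methoxymethylidene)triphenylphosphorane gives the enol ether; its E/Z composition is not decisive because the α-bromo ether centre formed in step 7 epimerises readily.

Step 7
Reactants: 12 3-(2-methoxyethenyl)-1-(triisopropylsilyl)indole
Product: 14 3-[(Z)-1-bromo-2-methoxyethenyl]-1-(triisopropylsilyl)indole, via dibromide 13 (not isolated)
Conditions: Br2 (1.0 equiv), CH2Cl2, −78 °C; then DBU, −78 → 0 °C; chromatography on Et3N-deactivated silica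
Reagents that add atoms: bromine, BrBr
Why: Bromination–dehydrobromination of an enol ether, in which Br2 adds across the electron-rich C=C and DBU removes the acidic proton on the indolyl- and bromine-bearing carbon with loss of the ether-activated bromide; the isomer with bromine cis to methoxy and the indole trans to it is the less crowded one and should predominate, and it is separated from any other isomer.

Step 8
Reactants: 14 3-[(Z)-1-bromo-2-methoxyethenyl]-1-(triisopropylsilyl)indole; 9 methyl 3-(2-methoxy-3,4-dioxocyclobut-1-en-1-yl)-2-(2-methylbut-3-en-2-yl)indole-1-carboxylate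
Product: 16 methyl 3-{3-hydroxy-2-methoxy-3-[(Z)-2-methoxy-1-(1-triisopropylsilylindol-3-yl)ethenyl]-4-oxocyclobut-1-en-1-yl}-2-(2-methylbut-3-en-2-yl)indole-1-carboxylate (racemic), via vinyllithium 15 (not isolated)
Conditions: 14, t-BuLi (2.0 equiv), THF, −78 °C; cannulate into 9, THF, −78 °C; aq NH4Cl, −78 °C; rapid filtration through Et3N-deactivated silica
Reagents that add atoms: none
Why: Bromine–lithium exchange with retention gives a vinyllithium whose lithium is cis to, and coordinated by, the methoxy oxygen (so LiOMe is not lost at −78 °C), and this adds 1,2 to the ketone carbonyl of 9 next to the methoxy-bearing carbon, the usual site for 3-alkoxy-4-arylcyclobutenediones because the other carbonyl is a vinylogous ester, while indole A is N-acylated and twisted out of conjugation by its tertiary C2 substituent; the carbinol centre forms as a racemate and is destroyed in step 9.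

Step 9
Reactants: 16 methyl 3-{3-hydroxy-2-methoxy-3-[(Z)-2-methoxy-1-(1-triisopropylsilylindol-3-yl)ethenyl]-4-oxocyclobut-1-en-1-yl}-2-(2-methylbut-3-en-2-yl)indole-1-carboxylate
Product: 20 2,5-dimethoxy-3-[1-(triisopropylsilyl)indol-3-yl]-6-[1-(methoxycarbonyl)-2-(2-methylbut-3-en-2-yl)indol-3-yl]cyclohexa-2,5-diene-1,4-dione, via dienylketene 17 (not isolated), via cyclohexadienone 18 (not isolated), via hydroquinone 19 (not isolated)
Conditions: toluene (degassed, dilute), 110 °C; cool to rt; Ag2O
Reagents that add atoms: none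
Why: Heating opens the strained cyclobutenone by a conrotatory four-electron electrocyclic cleavage of the C(=O)–C(OH) bond, the hydroxyl donor turning outward so that the alkenyl arm lies cis to the ketene in dienylketene 17. A disrotatory six-electron electrocyclization then joins the ketene carbon to the methoxy-bearing vinyl carbon, closing the six-membered carbocycle (quinone C1–C2) as cyclohexadienone 18. Enolization of 18 erases its only sp3 ring carbon and gives hydroquinone 19, which Ag2O dehydrogenates to the quinone, so no stereocentre is formed or needed. The closest known reaction is the Moore rearrangement of 4-alkenyl-4-hydroxycyclobutenones made from squaric acid derivatives. The step needs only outward rotation of the hydroxyl, which its donor character secures, and ring opening in the other sense is unproductive and reversible. The para arrangement of the two indoles and of the two methoxy groups is already fixed by the site of addition in step 8, and strain release plus aromatization drive the change.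

Step 10
Reactants: 20 2,5-dimethoxy-3-[1-(triisopropylsilyl)indol-3-yl]-6-[1-(methoxycarbonyl)-2-(2-methylbut-3-en-2-yl)indol-3-yl]cyclohexa-2,5-diene-1,4-dione
Product: 22 2,5-dimethoxy-3-(1H-indol-3-yl)-6-[2-(2-methylbut-3-en-2-yl)-1H-indol-3-yl]cyclohexa-2,5-diene-1,4-dione (target), via N-silyl quinone 21 (not isolated)
Conditions: K2CO3 (cat.), MeOH–THF, 0 °C → rt; concentrate; Bu4NF, THF, 0 °C; aq NH4Cl
Reagents that add atoms: none
Why: Base-catalysed methanolysis (transesterification) of the activated N-acylindole carbamate releases dimethyl carbonate, and fluoride-induced desilylation then frees the second indole nitrogen; methoxide exchange at the quinone methoxy carbons is degenerate, so the dimethoxyquinone should be unchanged.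

**Compound list**

1 | 2,2-dimethylbut-3-enoic acid | C=CC(C)(C)C(=O)O | starting material
2 | 2-methylaniline | Cc1ccccc1N | starting material
3 | 2,2-dimethylbut-3-enoyl chloride | C=CC(C)(C)C(=O)Cl | intermediate (not isolated)
4 | N-(2-methylphenyl)-2,2-dimethylbut-3-enamide | C=CC(C)(C)C(=O)Nc1ccccc1C | intermediate
5 | 2-(2-methylbut-3-en-2-yl)-1H-indole | C=CC(C)(C)c1cc2ccccc2[nH]1 | intermediate
6 | 3,4-dichlorocyclobut-3-ene-1,2-dione (squaric acid dichloride) | O=C1C(=O)C(Cl)=C1Cl | starting material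
7 | 3-chloro-4-[2-(2-methylbut-3-en-2-yl)-1H-indol-3-yl]cyclobut-3-ene-1,2-dione | C=CC(C)(C)c1[nH]c2ccccc2c1C1=C(Cl)C(=O)C1=O | intermediate (not isolated)
8 | 3-methoxy-4-[2-(2-methylbut-3-en-2-yl)-1H-indol-3-yl]cyclobut-3-ene-1,2-dione | C=CC(C)(C)c1[nH]c2ccccc2c1C1=C(OC)C(=O)C1=O | intermediate
9 | methyl 3-(2-methoxy-3,4-dioxocyclobut-1-en-1-yl)-2-(2-methylbut-3-en-2-yl)indole-1-carboxylate | C=CC(C)(C)c1n(C(=O)OC)c2ccccc2c1C1=C(OC)C(=O)C1=O | intermediate
10 | 1H-indole-3-carbaldehyde | O=Cc1c[nH]c2ccccc12 | starting material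
11 | 1-(triisopropylsilyl)indole-3-carbaldehyde | O=Cc1cn([Si](C(C)C)(C(C)C)C(C)C)c2ccccc12 | intermediate
12 | 3-(2-methoxyethenyl)-1-(triisopropylsilyl)indole (E/Z mixture) | COC=Cc1cn([Si](C(C)C)(C(C)C)C(C)C)c2ccccc12 | intermediate
13 | 3-(1,2-dibromo-2-methoxyethyl)-1-(triisopropylsilyl)indole (diastereomer mixture) | COC(Br)C(Br)c1cn([Si](C(C)C)(C(C)C)C(C)C)c2ccccc12 | intermediate (not isolated)
14 | 3-[(Z)-1-bromo-2-methoxyethenyl]-1-(triisopropylsilyl)indole (Br cis to OMe) | CO/C=C(\Br)c1cn([Si](C(C)C)(C(C)C)C(C)C)c2ccccc12 | intermediate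
15 | (E)-[2-methoxy-1-(1-triisopropylsilylindol-3-yl)ethenyl]lithium (Li cis to OMe) | CO/C=C(\[Li])c1cn([Si](C(C)C)(C(C)C)C(C)C)c2ccccc12 | intermediate (not isolated)
16 | methyl 3-{3-hydroxy-2-methoxy-3-[(Z)-2-methoxy-1-(1-triisopropylsilylindol-3-yl)ethenyl]-4-oxocyclobut-1-en-1-yl}-2-(2-methylbut-3-en-2-yl)indole-1-carboxylate (racemic) | C=CC(C)(C)c1n(C(=O)OC)c2ccccc2c1C1=C(OC)C(O)(/C(c2cn([Si](C(C)C)(C(C)C)C(C)C)c3ccccc23)=C\OC)C1=O | intermediate
17 | methyl 3-[(3Z,5Z)-4-hydroxy-3,6-dimethoxy-1-oxo-5-(1-triisopropylsilylindol-3-yl)hexa-1,3,5-trien-2-yl]-2-(2-methylbut-3-en-2-yl)indole-1-carboxylate (dienylketene) | O=C=C(c1c(C(C)(C)C=C)n(C(=O)OC)c2ccccc12)\C(OC)=C(O)/C(c1cn([Si](C(C)C)(C(C)C)C(C)C)c2ccccc12)=C\OC | intermediate (not isolated)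
18 | methyl 3-[3-hydroxy-2,5-dimethoxy-6-oxo-4-(1-triisopropylsilylindol-3-yl)cyclohexa-1,3-dien-1-yl]-2-(2-methylbut-3-en-2-yl)indole-1-carboxylate (racemic) | COC1C(=O)C(c2c(C(C)(C)C=C)n(C(=O)OC)c3ccccc23)=C(OC)C(O)=C1c1cn([Si](C(C)C)(C(C)C)C(C)C)c2ccccc12 | intermediate (not isolated)
19 | methyl 3-[3,6-dihydroxy-2,5-dimethoxy-4-(1-triisopropylsilylindol-3-yl)phenyl]-2-(2-methylbut-3-en-2-yl)indole-1-carboxylate | C=CC(C)(C)c1n(C(=O)OC)c2ccccc2c1-c1c(OC)c(O)c(-c2cn([Si](C(C)C)(C(C)C)C(C)C)c3ccccc23)c(OC)c1O | intermediate (not isolated)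
20 | 2,5-dimethoxy-3-[1-(triisopropylsilyl)indol-3-yl]-6-[1-(methoxycarbonyl)-2-(2-methylbut-3-en-2-yl)indol-3-yl]cyclohexa-2,5-diene-1,4-dione | C=CC(C)(C)c1n(C(=O)OC)c2ccccc2c1C1=C(OC)C(=O)C(c2cn([Si](C(C)C)(C(C)C)C(C)C)c3ccccc23)=C(OC)C1=O | intermediate
21 | 2,5-dimethoxy-3-[1-(triisopropylsilyl)indol-3-yl]-6-[2-(2-methylbut-3-en-2-yl)-1H-indol-3-yl]cyclohexa-2,5-diene-1,4-dione | C=CC(C)(C)c1[nH]c2ccccc2c1C1=C(OC)C(=O)C(c2cn([Si](C(C)C)(C(C)C)C(C)C)c3ccccc23)=C(OC)C1=O | intermediate (not isolated)
22 | 2,5-dimethoxy-3-(1H-indol-3-yl)-6-[2-(2-methylbut-3-en-2-yl)-1H-indol-3-yl]cyclohexa-2,5-diene-1,4-dione | C=CC(C)(C)c1[nH]c2ccccc2c1C1=C(OC)C(=O)C(c2c[nH]c3ccccc23)=C(OC)C1=O | target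

**Step count**

Total: 10 steps. Longest linear sequence: 7 steps (steps 1, 2, 3, 4, 8, 9, 10); the indole B branch (steps 5, 6, 7) joins at step 8.

**Steps most likely to fail**

Step 7. The dibromide may lose hydrogen bromide in the wrong direction (ionization at the indolylmethyl carbon and proton loss from the acetal carbon), the alkene may form with the wrong geometry, or bromide may strip the N-silyl group. The fallback sets out from aldehyde 11 and comes back at vinyllithium 15. Methoxymethyllithium (from Bu3SnCH2OMe and n-BuLi, THF, −78 °C) should add to 11 to give 2-methoxy-1-[1-(triisopropylsilyl)indol-3-yl]ethanol F1. Oxidation with MnO2 in CH2Cl2 should give 2-methoxy-1-[1-(triisopropylsilyl)indol-3-yl]ethanone F2. KN(SiMe3)2 and PhNTf2 (THF, −78 °C) should trap the potassium-chelated Z-enolate as (Z)-2-methoxy-1-[1-(triisopropylsilyl)indol-3-yl]ethenyl trifluoromethanesulfonate F3. Stannylation with Me3SnSnMe3, Pd(PPh3)4 (zerovalent palladium) and LiCl in THF at 60 °C should give, with retention, trimethyl{(Z)-2-methoxy-1-[1-(triisopropylsilyl)indol-3-yl]ethenyl}stannane F4. Tin–lithium exchange with MeLi (THF, −78 °C) then gives 15, which is used in step 8 as before. This sequence fixes both the position of the metal and its cis relation to methoxy without a halogenation of the enol ether.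

Step 8. The vinyllithium may attack the wrong carbonyl (the one flanking the indolyl-bearing carbon) or the carbamate, or may decompose by loss of lithium methoxide before it adds. The fallback leaves the squarate assembly, sets out from indole 5 and comes back at target 22.
- Acid-promoted conjugate addition of 5 to 2,5-dichloro-1,4-benzoquinone (AcOH, THF) should give 2,5-dichloro-3-[2-(2-methylbut-3-en-2-yl)-1H-indol-3-yl]benzene-1,4-diol F5, which DDQ oxidises to 2,5-dichloro-3-[2-(2-methylbut-3-en-2-yl)-1H-indol-3-yl]cyclohexa-2,5-diene-1,4-dione F6.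
- A second acid-promoted addition, of commercial 1H-indole at the only free quinone carbon, should give 2,5-dichloro-3-(1H-indol-3-yl)-6-[2-(2-methylbut-3-en-2-yl)-1H-indol-3-yl]benzene-1,4-diol F7, which DDQ oxidises to 2,5-dichloro-3-(1H-indol-3-yl)-6-[2-(2-methylbut-3-en-2-yl)-1H-indol-3-yl]cyclohexa-2,5-diene-1,4-dione F8.
- NaOH in MeOH–H2O should replace both chlorides by addition–elimination to give 2,5-dihydroxy-3-(1H-indol-3-yl)-6-[2-(2-methylbut-3-en-2-yl)-1H-indol-3-yl]cyclohexa-2,5-diene-1,4-dione F9.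
- Me3SiCHN2 in MeOH–CH2Cl2 should methylate the two acidic vinylogous-acid hydroxyls to give 22.

Step 9. The free hydroxyl may intercept the ketene (lactonisation to a furanone after ring opening in the unwanted sense), or the doubly allylic carbinol may ionise before the ring opens. The fallback sets out from 9 (with vinyllithium 15) and comes back at hydroquinone 19. The addition mixture of step 8 is quenched with Me3SiCl at −78 °C instead of NH4Cl, which should give methyl 3-{2-methoxy-3-[(Z)-2-methoxy-1-(1-triisopropylsilylindol-3-yl)ethenyl]-4-oxo-3-(trimethylsilyloxy)cyclobut-1-en-1-yl}-2-(2-methylbut-3-en-2-yl)indole-1-carboxylate F10. Heating in toluene at 110 °C should open it to the silyloxy dienylketene methyl 3-[(3Z,5Z)-3,6-dimethoxy-1-oxo-5-(1-triisopropylsilylindol-3-yl)-4-(trimethylsilyloxy)hexa-1,3,5-trien-2-yl]-2-(2-methylbut-3-en-2-yl)indole-1-carboxylate F11, which cannot lactonise. Six-electron closure should give methyl 3-[2,5-dimethoxy-6-oxo-4-(1-triisopropylsilylindol-3-yl)-3-(trimethylsilyloxy)cyclohexa-1,3-dien-1-yl]-2-(2-methylbut-3-en-2-yl)indole-1-carboxylate F12, which enolises to methyl 3-[6-hydroxy-2,5-dimethoxy-4-(1-triisopropylsilylindol-3-yl)-3-(trimethylsilyloxy)phenyl]-2-(2-methylbut-3-en-2-yl)indole-1-carboxylate F13. Citric acid in MeOH should remove the aryl silyl ether to give 19, which Ag2O oxidises to 20 as in step 9.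

**Further compounds**

F1 | step 7 | 2-methoxy-1-[1-(triisopropylsilyl)indol-3-yl]ethanol (racemic) | COCC(O)c1cn([Si](C(C)C)(C(C)C)C(C)C)c2ccccc12
F2 | step 7 | 2-methoxy-1-[1-(triisopropylsilyl)indol-3-yl]ethanone | COCC(=O)c1cn([Si](C(C)C)(C(C)C)C(C)C)c2ccccc12
F3 | step 7 | (Z)-2-methoxy-1-[1-(triisopropylsilyl)indol-3-yl]ethenyl trifluoromethanesulfonate | CO/C=C(\OS(=O)(=O)C(F)(F)F)c1cn([Si](C(C)C)(C(C)C)C(C)C)c2ccccc12
F4 | step 7 | trimethyl{(Z)-2-methoxy-1-[1-(triisopropylsilyl)indol-3-yl]ethenyl}stannane | CO/C=C(\[Sn](C)(C)C)c1cn([Si](C(C)C)(C(C)C)C(C)C)c2ccccc12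
F5 | step 8 | 2,5-dichloro-3-[2-(2-methylbut-3-en-2-yl)-1H-indol-3-yl]benzene-1,4-diol | C=CC(C)(C)c1[nH]c2ccccc2c1-c1c(Cl)c(O)cc(Cl)c1O
F6 | step 8 | 2,5-dichloro-3-[2-(2-methylbut-3-en-2-yl)-1H-indol-3-yl]cyclohexa-2,5-diene-1,4-dione | C=CC(C)(C)c1[nH]c2ccccc2c1C1=C(Cl)C(=O)C=C(Cl)C1=O
F7 | step 8 | 2,5-dichloro-3-(1H-indol-3-yl)-6-[2-(2-methylbut-3-en-2-yl)-1H-indol-3-yl]benzene-1,4-diol | C=CC(C)(C)c1[nH]c2ccccc2c1-c1c(Cl)c(O)c(-c2c[nH]c3ccccc23)c(Cl)c1O
F8 | step 8 | 2,5-dichloro-3-(1H-indol-3-yl)-6-[2-(2-methylbut-3-en-2-yl)-1H-indol-3-yl]cyclohexa-2,5-diene-1,4-dione | C=CC(C)(C)c1[nH]c2ccccc2c1C1=C(Cl)C(=O)C(c2c[nH]c3ccccc23)=C(Cl)C1=O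
F9 | step 8 | 2,5-dihydroxy-3-(1H-indol-3-yl)-6-[2-(2-methylbut-3-en-2-yl)-1H-indol-3-yl]cyclohexa-2,5-diene-1,4-dione | C=CC(C)(C)c1[nH]c2ccccc2c1C1=C(O)C(=O)C(c2c[nH]c3ccccc23)=C(O)C1=O
F10 | step 9 | methyl 3-{2-methoxy-3-[(Z)-2-methoxy-1-(1-triisopropylsilylindol-3-yl)ethenyl]-4-oxo-3-(trimethylsilyloxy)cyclobut-1-en-1-yl}-2-(2-methylbut-3-en-2-yl)indole-1-carboxylate (racemic) | C=CC(C)(C)c1n(C(=O)OC)c2ccccc2c1C1=C(OC)C(O[Si](C)(C)C)(/C(c2cn([Si](C(C)C)(C(C)C)C(C)C)c3ccccc23)=C\OC)C1=O
F11 | step 9 | methyl 3-[(3Z,5Z)-3,6-dimethoxy-1-oxo-5-(1-triisopropylsilylindol-3-yl)-4-(trimethylsilyloxy)hexa-1,3,5-trien-2-yl]-2-(2-methylbut-3-en-2-yl)indole-1-carboxylate | O=C=C(c1c(C(C)(C)C=C)n(C(=O)OC)c2ccccc12)\C(OC)=C(O[Si](C)(C)C)/C(c1cn([Si](C(C)C)(C(C)C)C(C)C)c2ccccc12)=C\OC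
F12 | step 9 | methyl 3-[2,5-dimethoxy-6-oxo-4-(1-triisopropylsilylindol-3-yl)-3-(trimethylsilyloxy)cyclohexa-1,3-dien-1-yl]-2-(2-methylbut-3-en-2-yl)indole-1-carboxylate (racemic) | COC1C(=O)C(c2c(C(C)(C)C=C)n(C(=O)OC)c3ccccc23)=C(OC)C(O[Si](C)(C)C)=C1c1cn([Si](C(C)C)(C(C)C)C(C)C)c2ccccc12
F13 | step 9 | methyl 3-[6-hydroxy-2,5-dimethoxy-4-(1-triisopropylsilylindol-3-yl)-3-(trimethylsilyloxy)phenyl]-2-(2-methylbut-3-en-2-yl)indole-1-carboxylate | C=CC(C)(C)c1n(C(=O)OC)c2ccccc2c1-c1c(OC)c(O[Si](C)(C)C)c(-c2cn([Si](C(C)C)(C(C)C)C(C)C)c3ccccc23)c(OC)c1O
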